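Agastinol is cut at its C9 ester to a lariciresinol-type alcohol. Its oxolane (O1, C2–C5) carries the one-carbon arms C9 (on C3) and C7' (on C4) cis to each other and both trans to the C2 aryl group. That pattern is what remains when a two-carbon bridge laid on one face of a C3=C4 alkene is later severed. The key step therefore adds an aryl keteniminium ion to an enantiopure (R)-2-aryl-2,5-dihydrofuran, forming C3–C9 and C4–C7', a cyclobutane and three stereocentres at once. Baeyer–Villiger oxidation and hydrogenolysis then cut C9–C7'. The precursor comes from an asymmetric Heck reaction and bears an acetoxy, not alkoxy, aryl ring.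

Key step: step 6

Atom labels: oxolane O1, C2 (aryl), C3 (arm C9), C4 (arm C7'), C5. Ring A is the aryl group on C2 and ring B the aryl group on C7'.

Assumption: (S)-t-Bu-PHOX is taken to give the (R)-2-aryl-2,5-dihydrofuran, as in the parent phenyl series; the antipodal ligand is equally available if the sense is opposite.

Design points:
- **Protecting groups.** Ring A carries an acetate and only ring B a benzyl ether.
  - A benzyl ether on ring A would be lost in the hydrogenolysis of step 8. That would leave a para-hydroxybenzylic C2–O1 bond open to over-reduction.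
  - As a donor, it would also help the allylic, benzylic C2–O1 bond to ionise in step 6.
  - An acceptor on ring A and a donor on ring B make the two benzylic C–O bonds of the lactone electronically different. The donor on ring B also directs the Baeyer–Villiger migration.
- **Timing of the acetate.** It is installed after the aldehyde-to-phenol oxidation, because an acyloxy-substituted ring migrates poorly there.
- **Heck ligand.** The Heck step needs a P,N ligand. Chelating diphosphines lead mainly to the isomerised 2-aryl-2,3-dihydrofuran.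
- **Starting materials.** All four are catalogue items: O-benzylvanillin, 2,3-dihydrofuran, O-benzylhomovanillic acid and 4-acetoxybenzoic acid.

Step 1
Reactants: 1 4-(benzyloxy)-3-methoxybenzaldehyde (O-benzylvanillin)
Product: 3 4-(benzyloxy)-3-methoxyphenol, via aryl formate 2 (not isolated)
Conditions: mCPBA, CH2Cl2, 0 °C → rt; then K2CO3 (cat.), MeOH, rt
Reagents that add atoms: mCPBA, O=C(OO)c1cccc(Cl)c1
Why: Baeyer–Villiger (Dakin-type) oxidation in which the para-alkoxy ring migrates to oxygen in preference to hydride, after which the very labile formate is removed by mild methanolysis.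

Step 2
Reactants: 3 4-(benzyloxy)-3-methoxyphenol
Product: 4 4-(benzyloxy)-3-methoxyphenyl trifluoromethanesulfonate
Conditions: Tf2O, pyridine, CH2Cl2, 0 °C
Reagents that add atoms: triflic anhydride, O=S(=O)(OS(=O)(=O)C(F)(F)F)C(F)(F)F
Why: Routine O-sulfonylation (triflation) of a phenol, chosen because a non-coordinating leaving group lets the later Heck reaction run through a cationic arylpalladium complex.

Step 3
Reactants: 4 4-(benzyloxy)-3-methoxyphenyl trifluoromethanesulfonate
Product: 6 2-methoxy-4-(triflyloxy)phenyl acetate, via phenol triflate 5 (not isolated)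
Conditions: H2 (1 atm), 10% Pd/C, EtOAc, rt; filter; Ac2O, Et3N, DMAP (cat.), rt
Reagents that add atoms: acetic anhydride, CC(=O)OC(C)=O
Why: Hydrogenolytic debenzylation followed by DMAP-catalysed O-acetylation, feasible because an aryl benzyl ether is cleaved quickly under neutral conditions whereas reduction of an aryl triflate needs added base.

Step 4
Reactants: 6 2-methoxy-4-(triflyloxy)phenyl acetate; 7 2,3-dihydrofuran
Product: 8 4-[(2R)-2,5-dihydrofuran-2-yl]-2-methoxyphenyl acetate
Conditions: Pd2(dba)3 (1.5 mol %), (S)-t-Bu-PHOX (6 mol %), i-Pr2NEt (2 equiv), 7 (5 equiv), THF, 60 °C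
Reagents that add atoms: none
Why: Asymmetric intermolecular Mizoroki–Heck arylation in which the cationic aryl–Pd complex adds syn to the enol ether with aryl on the oxygen-bearing carbon, syn β-hydride elimination on the far side gives the 2,5-dihydrofuran, the P,N ligand lets the alkene leave Pd–H before re-insertion, and the tert-butyl oxazoline selects the alkene face so that C2 is set as R.

Step 5
Reactants: 9 2-[4-(benzyloxy)-3-methoxyphenyl]acetic acid
Product: 11 2-[4-(benzyloxy)-3-methoxyphenyl]-1-(pyrrolidin-1-yl)ethanone, via acyl imidazole 10 (not isolated)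
Conditions: CDI, THF, rt; then pyrrolidine, rt
Reagents that add atoms: pyrrolidine, C1CCNC1; 1,1'-carbonyldiimidazole, O=C(n1ccnc1)n1ccnc1 (imidazolyl group of 10 only)
Why: Standard acyl-imidazole amide coupling that delivers the tertiary pyrrolidine amide, a class that is O-triflated cleanly and gives compact, reactive keteniminium ions.

Step 6
Reactants: 8 4-[(2R)-2,5-dihydrofuran-2-yl]-2-methoxyphenyl acetate; 11 2-[4-(benzyloxy)-3-methoxyphenyl]-1-(pyrrolidin-1-yl)ethanone
Product: 15 (1S,4R,5R,7R)-4-(4-acetoxy-3-methoxyphenyl)-7-[4-(benzyloxy)-3-methoxyphenyl]-3-oxabicyclo[3.2.0]heptan-6-one (cis-fused; ring A anti to the cyclobutanone; ring B exo), via O-triflyl iminium triflate 12 (not isolated), via keteniminium triflate 13 (not isolated), via cyclobutaniminium triflate 14 (not isolated)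
Conditions: 11 (1.5 equiv), Tf2O (1.6 equiv), DCE, −20 °C; 8 + 2,4,6-collidine (2 equiv) added slowly, −20 → 60 °C; then H2O, 40 °C
Reagents that add atoms: water, O; triflic anhydride, O=S(=O)(OS(=O)(=O)C(F)(F)F)C(F)(F)F (triflate counter-ion of 12, 13 and 14 only)
Why: Tf2O converts amide 11 into the O-triflyl iminium salt 12, collidine removes TfOH to give keteniminium ion 13, the C3=C4 π bond attacks its sp carbon C9, and the positive charge growing on C4 is captured at once by the enamine carbon C7', a closure that is stepwise in timing but suprafacial on the alkene; water then hydrolyses iminium salt 14 to ketone 15. The closest known reaction type is the keteniminium–alkene (2+2) cycloaddition of ions made from tertiary amides, arylacetamides included, with unactivated cyclic alkenes such as cyclopentene. The single new ring, cyclobutane C3–C4–C7'–C9, closes by intermolecular (2+2) annulation and is necessarily cis-fused to the oxolane because both bonds go to the same alkene face. C3 and C4 are controlled by the C2 stereocentre, whose aryl group shields one face of the nearly flat ring so that C9 and C7' arrive anti to it (2,3-trans and 3,4-cis), while C7' should settle as the exo-aryl epimer through iminium–enamine and keto–enol equilibration and is erased in step 8. The step needs regioselectivity (C9 to C3): C2 bears O1 and an aryl ring made electron-poor by its acetate, so cationic character is tolerated better at C4 than at C3, aryl bridging from C2 is discouraged, and the bulky aryl-bearing terminus ends beside the C5 methylene and not beside C2. The same acetate should slow ionisation of the allylic benzylic C2–O1 bond and acylation of ring A by 13, and the excess of hindered base keeps free triflic acid out of the medium.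

Step 7
Reactants: 15 (1S,4R,5R,7R)-4-(4-acetoxy-3-methoxyphenyl)-7-[4-(benzyloxy)-3-methoxyphenyl]-3-oxabicyclo[3.2.0]heptan-6-one
Product: 16 (3R,3aS,6R,6aR)-6-(4-acetoxy-3-methoxyphenyl)-3-[4-(benzyloxy)-3-methoxyphenyl]tetrahydro-1H,3H-furo[3,4-c]furan-1-one
Conditions: mCPBA (1.2 equiv), CH2Cl2, 0 °C → rt
Reagents that add atoms: mCPBA, O=C(OO)c1cccc(Cl)c1
Why: Baeyer–Villiger oxidation, fast for a strained cyclobutanone, in which the secondary benzylic C7' activated by the para-benzyloxy ring should migrate with retention in preference to C3, which is deactivated by the oxygen-bearing C2 next to it, giving the cis-fused lactone.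

Step 8
Reactants: 16 (3R,3aS,6R,6aR)-6-(4-acetoxy-3-methoxyphenyl)-3-[4-(benzyloxy)-3-methoxyphenyl]tetrahydro-1H,3H-furo[3,4-c]furan-1-one
Product: 18 (2R,3R,4S)-2-(4-acetoxy-3-methoxyphenyl)-4-(4-hydroxy-3-methoxybenzyl)oxolane-3-carboxylic acid, via phenolic lactone 17 (not isolated)
Conditions: H2 (1 atm), 10% Pd/C, EtOAc–AcOH (9:1), rt
Reagents that add atoms: none
Why: Catalytic hydrogenolysis in which the aryl benzyl ether goes first and the C7'–O bond, a benzylic carboxylate on a now para-hydroxy ring, should be cleaved much faster than the C2–O1 alkyl ether on the acetoxy-deactivated ring, so that C7' becomes CH2 and C9 a carboxyl group while C2, C3 and C4 are untouched.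

Step 9
Reactants: 18 (2R,3R,4S)-2-(4-acetoxy-3-methoxyphenyl)-4-(4-hydroxy-3-methoxybenzyl)oxolane-3-carboxylic acid
Product: 19 4-[(2R,3S,4S)-4-(4-hydroxy-3-methoxybenzyl)-3-(hydroxymethyl)oxolan-2-yl]-2-methoxyphenyl acetate
Conditions: BH3·THF (3 equiv), THF, 0 °C → rt; then MeOH
Reagents that add atoms: none
Why: Chemoselective borane reduction of a carboxylic acid, which outruns attack on an aryl acetate at this temperature and is non-basic, so that C3 next to the carboxyl group cannot epimerise (its descriptor changes from R to S only through the priority rules).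

Step 10
Reactants: 19 4-[(2R,3S,4S)-4-(4-hydroxy-3-methoxybenzyl)-3-(hydroxymethyl)oxolan-2-yl]-2-methoxyphenyl acetate; 20 4-acetoxybenzoic acid
Product: 21 [(2R,3S,4S)-2-(4-acetoxy-3-methoxyphenyl)-4-(4-hydroxy-3-methoxybenzyl)oxolan-3-yl]methyl 4-acetoxybenzoate
Conditions: PPh3, DIAD, THF, 0 °C → rt
Reagents that add atoms: none
Why: Mitsunobu esterification in which the carboxylic acid (pKa about 4) is the pronucleophile that is deprotonated and its carboxylate displaces the activated primary oxygen at C9, while the hindered guaiacol OH (pKa about 10) should stay out and no stereocentre is involved.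

Step 11
Reactants: 21 [(2R,3S,4S)-2-(4-acetoxy-3-methoxyphenyl)-4-(4-hydroxy-3-methoxybenzyl)oxolan-3-yl]methyl 4-acetoxybenzoate
Product: 22 agastinol, [(2R,3S,4S)-4-(4-hydroxy-3-methoxybenzyl)-2-(4-hydroxy-3-methoxyphenyl)oxolan-3-yl]methyl 4-hydroxybenzoate
Conditions: pyrrolidine (6 equiv), THF, 0 °C → rt; aq citric acid work-up
Reagents that add atoms: none
Why: Aminolysis of activated phenolic esters, in which both aryl acetates acylate the secondary amine readily whereas the alkyl benzoate at C9 is inert to amines at this temperature, so the phenols are freed without ester exchange.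

Compound list
1 | 4-(benzyloxy)-3-methoxybenzaldehyde | COc1cc(C=O)ccc1OCc1ccccc1 | starting material
2 | 4-(benzyloxy)-3-methoxyphenyl formate | COc1cc(OC=O)ccc1OCc1ccccc1 | intermediate
3 | 4-(benzyloxy)-3-methoxyphenol | COc1cc(O)ccc1OCc1ccccc1 | intermediate
4 | 4-(benzyloxy)-3-methoxyphenyl trifluoromethanesulfonate | COc1cc(OS(=O)(=O)C(F)(F)F)ccc1OCc1ccccc1 | intermediate
5 | 4-hydroxy-3-methoxyphenyl trifluoromethanesulfonate | COc1cc(OS(=O)(=O)C(F)(F)F)ccc1O | intermediate
6 | 2-methoxy-4-(triflyloxy)phenyl acetate | COc1cc(OS(=O)(=O)C(F)(F)F)ccc1OC(C)=O | intermediate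
7 | 2,3-dihydrofuran | C1=COCC1 | starting material
8 | 4-[(2R)-2,5-dihydrofuran-2-yl]-2-methoxyphenyl acetate | C1O[C@@H](c2ccc(OC(C)=O)c(OC)c2)C=C1 | intermediate
9 | 2-[4-(benzyloxy)-3-methoxyphenyl]acetic acid | COc1cc(CC(=O)O)ccc1OCc1ccccc1 | starting material
10 | 2-[4-(benzyloxy)-3-methoxyphenyl]-1-(imidazol-1-yl)ethanone | COc1cc(CC(=O)n2ccnc2)ccc1OCc1ccccc1 | intermediate
11 | 2-[4-(benzyloxy)-3-methoxyphenyl]-1-(pyrrolidin-1-yl)ethanone | COc1cc(CC(=O)N2CCCC2)ccc1OCc1ccccc1 | intermediate
12 | 1-{2-[4-(benzyloxy)-3-methoxyphenyl]-1-(triflyloxy)ethylidene}pyrrolidinium triflate | COc1cc(CC(OS(=O)(=O)C(F)(F)F)=[N+]2CCCC2)ccc1OCc1ccccc1.[O-]S(=O)(=O)C(F)(F)F | intermediate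
13 | 1-{2-[4-(benzyloxy)-3-methoxyphenyl]ethenylidene}pyrrolidinium triflate | COc1cc(C=C=[N+]2CCCC2)ccc1OCc1ccccc1.[O-]S(=O)(=O)C(F)(F)F | intermediate
14 | cyclobutaniminium triflate, the C9=N+ pyrrolidinium form of 15 (C7' epimers) | COc1cc(C2[C@@H]3CO[C@@H](c4ccc(OC(C)=O)c(OC)c4)[C@@H]3C2=[N+]5CCCC5)ccc1OCc1ccccc1.[O-]S(=O)(=O)C(F)(F)F | intermediate
15 | (1S,4R,5R,7R)-4-(4-acetoxy-3-methoxyphenyl)-7-[4-(benzyloxy)-3-methoxyphenyl]-3-oxabicyclo[3.2.0]heptan-6-one | COc1cc([C@H]2[C@@H]3CO[C@@H](c4ccc(OC(C)=O)c(OC)c4)[C@@H]3C2=O)ccc1OCc1ccccc1 | intermediate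
16 | (3R,3aS,6R,6aR)-6-(4-acetoxy-3-methoxyphenyl)-3-[4-(benzyloxy)-3-methoxyphenyl]tetrahydro-1H,3H-furo[3,4-c]furan-1-one | COc1cc([C@H]2[C@@H]3CO[C@@H](c4ccc(OC(C)=O)c(OC)c4)[C@@H]3C(=O)O2)ccc1OCc1ccccc1 | intermediate
17 | (3R,3aS,6R,6aR)-6-(4-acetoxy-3-methoxyphenyl)-3-(4-hydroxy-3-methoxyphenyl)tetrahydro-1H,3H-furo[3,4-c]furan-1-one | COc1cc([C@H]2[C@@H]3CO[C@@H](c4ccc(OC(C)=O)c(OC)c4)[C@@H]3C(=O)O2)ccc1O | intermediate
18 | (2R,3R,4S)-2-(4-acetoxy-3-methoxyphenyl)-4-(4-hydroxy-3-methoxybenzyl)oxolane-3-carboxylic acid | COc1cc(C[C@@H]2CO[C@@H](c3ccc(OC(C)=O)c(OC)c3)[C@@H]2C(=O)O)ccc1O | intermediate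
19 | 4-[(2R,3S,4S)-4-(4-hydroxy-3-methoxybenzyl)-3-(hydroxymethyl)oxolan-2-yl]-2-methoxyphenyl acetate | COc1cc(C[C@@H]2CO[C@@H](c3ccc(OC(C)=O)c(OC)c3)[C@@H]2CO)ccc1O | intermediate
20 | 4-acetoxybenzoic acid | CC(=O)Oc1ccc(C(=O)O)cc1 | starting material
21 | [(2R,3S,4S)-2-(4-acetoxy-3-methoxyphenyl)-4-(4-hydroxy-3-methoxybenzyl)oxolan-3-yl]methyl 4-acetoxybenzoate | COc1cc(C[C@@H]2CO[C@@H](c3ccc(OC(C)=O)c(OC)c3)[C@@H]2COC(=O)c2ccc(OC(C)=O)cc2)ccc1O | intermediate
22 | agastinol | COc1cc(C[C@@H]2CO[C@@H](c3ccc(O)c(OC)c3)[C@@H]2COC(=O)c2ccc(O)cc2)ccc1O | target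

Total step count: 11. Longest linear sequence: 10 steps (steps 1–4 and 6–11); step 5 is a one-step side branch.

Steps most likely to fail

1. Step 6.
- **What may go wrong.** Regiocontrol may erode in the first C–C bond formation. The allylic benzylic ether may ring-open in the triflating medium during the long warm period. The cation may also be consumed by arene acylation.
- **Fallback.** The cationic heterocumulene is replaced by the neutral ketene, activated by a Lewis acid at low temperature.
- **Path.** It sets out from 9 (with 8 as partner). Oxalyl chloride and catalytic DMF in CH2Cl2 give 2-[4-(benzyloxy)-3-methoxyphenyl]acetyl chloride F1. Et3N in the presence of 8 releases [4-(benzyloxy)-3-methoxyphenyl]ketene F2. EtAlCl2 at −78 °C then promotes its ketene–alkene (2+2) cycloaddition to C3=C4. No triflic anhydride, heating or iminium hydrolysis is involved, and the lower temperature should favour selectivity. The route is rejoined at 15.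

2. Step 8.
- **What may go wrong.** Competing hydrogenolysis of the C2–O1 bond may open the oxolane, or the reaction may stall after debenzylation.
- **Fallback.** Ionic reduction replaces catalytic reduction.
- **Path.** It sets out from 16. Et3SiH and TFA in CH2Cl2 at 0 °C should ionise only the C7'–O bond. That bond has a carboxylate leaving group and gives a benzyloxy-stabilised cation, whereas a cation at C2 is disfavoured by the acetoxy ring. Hydride transfer gives (2R,3R,4S)-2-(4-acetoxy-3-methoxyphenyl)-4-[4-(benzyloxy)-3-methoxybenzyl]oxolane-3-carboxylic acid F3. A brief transfer hydrogenolysis (Pd/C, cyclohexa-1,4-diene, EtOAc) then removes only the aryl benzyl ether. The route is rejoined at 18.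

3. Step 7.
- **What may go wrong.** C3 may migrate in competition with C7', or the peracid may oxidise the electron-rich ring B.
- **Fallback.** Enolisation, not migratory aptitude, selects the bond to be cut.
- **Path.** It sets out from 15.
  - TMSOTf and Et3N give the aryl-conjugated C9=C7' trimethylsilyl enol ether F4. Enolisation towards the ring-fusion carbon C3 is disfavoured.
  - Catalytic OsO4 with NMO gives the 7'-hydroxy ketone F5.
  - NaIO4 in aqueous THF cleaves C9–C7' to (2R,3R,4S)-2-(4-acetoxy-3-methoxyphenyl)-4-[4-(benzyloxy)-3-methoxybenzoyl]oxolane-3-carboxylic acid F6. This compound is kept away from base so that C4 does not epimerise.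
  - Hydrogenation over Pd/C in EtOAc–AcOH takes the aryl ketone down to CH2 and removes the benzyl group. The route is rejoined at 18.

Further compounds
F1 | step 6 | 2-[4-(benzyloxy)-3-methoxyphenyl]acetyl chloride | COc1cc(CC(=O)Cl)ccc1OCc1ccccc1
F2 | step 6 | [4-(benzyloxy)-3-methoxyphenyl]ketene | COc1cc(C=C=O)ccc1OCc1ccccc1
F3 | step 8 | (2R,3R,4S)-2-(4-acetoxy-3-methoxyphenyl)-4-[4-(benzyloxy)-3-methoxybenzyl]oxolane-3-carboxylic acid | COc1cc(C[C@@H]2CO[C@@H](c3ccc(OC(C)=O)c(OC)c3)[C@@H]2C(=O)O)ccc1OCc1ccccc1
F4 | step 7 | C9=C7' trimethylsilyl enol ether of 15 | COc1cc(C=2[C@@H]3CO[C@@H](c4ccc(OC(C)=O)c(OC)c4)[C@@H]3C=2O[Si](C)(C)C)ccc1OCc1ccccc1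
F5 | step 7 | 7'-hydroxy ketone derived from 15 (C7' configuration open) | COc1cc(C2(O)[C@@H]3CO[C@@H](c4ccc(OC(C)=O)c(OC)c4)[C@@H]3C2=O)ccc1OCc1ccccc1
F6 | step 7 | (2R,3R,4S)-2-(4-acetoxy-3-methoxyphenyl)-4-[4-(benzyloxy)-3-methoxybenzoyl]oxolane-3-carboxylic acid | COc1cc(C(=O)[C@@H]2CO[C@@H](c3ccc(OC(C)=O)c(OC)c3)[C@@H]2C(=O)O)ccc1OCc1ccccc1
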